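**Retrosynthetic overview**

1. The target is read as a cis-fused (5β-H) labdane: the C-19 acid on C-4, H-5, the C-20 methyl on C-10 and the C-9 side chain all lie on one face, and C-13 is R. The last operations are desilylation and acetylation of the C-13 carbinol, which is carried in from (R)-linalool.
2. Key disconnection (ring B, closed last): the C9–C10 bond and the C8=C17 methylene lead back to lactone 15, in which the C-19 carboxyl is tied to C-10 of ring A as a bridged γ-lactone and C-5 carries an allylsilane chain.
3. Enabling feature: in ring A the C-19 carboxyl (on C-4) and C-10 are 1,3-syn, so the tertiary C10–O lactone bond is a latent C-10 cation. The C-6 branch on C-5 is anti to that bridge, which turns inversion at C-10 into the cis A/B fusion, and C-8(=C-17)/C-9 is the retron of an allylsilane.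
4. 15 comes from a B-alkyl Suzuki coupling of vinyl lactone 8 with the Z-bromoallylsilane 13, made from (R)-linalool by ozonolysis, dibromo-olefination and a trans-selective Negishi coupling.
5. Ring order: ring A first (asymmetric Robinson annulation, CBS reduction, anti-SN2' vinylation, acid lactonisation to the temporary lactone ring), ring B last. The lactone ring is opened in the key step and gives the free acid directly.

Key step: step 11

Remark on the chemistry: labdane numbering (C-1 to C-20) is used for all intermediates; the C-10 centre of lactones 8, 14 and 15 is only a relay, because it is ionised in step 11.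

**Route**

Step 1
Reactants: 1 ethyl 2-formylpropanoate; 2 pent-1-en-3-one (ethyl vinyl ketone)
Product: 4 ethyl (S)-1,3-dimethyl-4-oxocyclohex-2-ene-1-carboxylate, via keto-aldehyde Michael adduct 3 (not isolated)
Conditions: 9-amino-9-deoxy-epi-quinidine or 9-amino-9-deoxy-epi-quinine (20 mol %, using the pseudo-enantiomer that gives the S product), CF3CO2H (40 mol %), toluene, 40 °C; then p-TsOH·H2O (10 mol %), toluene, reflux, −H2O
Reagents that add atoms: none
Why: Amine-catalysed asymmetric Michael addition (the primary amine forms a hydrogen-bonded enamino ester with the formyl group and shields one face, which should set the quaternary C-4 centre as S) followed by intramolecular aldol condensation, i.e. an organocatalytic Robinson annulation in which only the six-membered enone can form.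

Step 2
Reactants: 4 ethyl (S)-1,3-dimethyl-4-oxocyclohex-2-ene-1-carboxylate
Product: 5 ethyl (1S,4R)-4-hydroxy-1,3-dimethylcyclohex-2-ene-1-carboxylate (OH cis to the ester)
Conditions: (S)-2-methyl-CBS-oxazaborolidine (10 mol %), BH3·SMe2, THF, −20 °C
Reagents that add atoms: none
Why: Corey–Bakshi–Shibata reduction: catalyst-controlled 1,2-hydride delivery (the 2-methylalkenyl branch acts as the large group) should set the carbinol centre as R, cis to the ester, and leaves the ester untouched.

Step 3
Reactants: 5 ethyl (1S,4R)-4-hydroxy-1,3-dimethylcyclohex-2-ene-1-carboxylate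
Product: 6 (1R,4S)-4-(ethoxycarbonyl)-2,4-dimethylcyclohex-2-en-1-yl pyridine-2-carboxylate
Conditions: pyridine-2-carboxylic acid, DCC, DMAP (cat.), CH2Cl2, 0 °C → rt
Reagents that add atoms: pyridine-2-carboxylic acid (picolinic acid), OC(=O)c1ccccn1
Why: Steglich esterification of a secondary allylic alcohol; no stereocentre is touched.

Step 4
Reactants: 6 (1R,4S)-4-(ethoxycarbonyl)-2,4-dimethylcyclohex-2-en-1-yl pyridine-2-carboxylate
Product: 7 ethyl (1S,2S)-2-ethenyl-1,3-dimethylcyclohex-3-ene-1-carboxylate (vinyl trans to the ester)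
Conditions: vinylmagnesium bromide, CuBr·SMe2 (10 mol %), THF, −40 → 0 °C
Reagents that add atoms: vinylmagnesium bromide, C=C[Mg]Br
Why: Copper-catalysed anti-SN2' allylic substitution of an allylic picolinate by a Grignard reagent (magnesium chelation by the picolinate activates the leaving group): the vinyl group enters C-5 on the face opposite the leaving group, i.e. trans to the ester, and the double bond moves to C10=C1.

Step 5
Reactants: 7 ethyl (1S,2S)-2-ethenyl-1,3-dimethylcyclohex-3-ene-1-carboxylate
Product: 8 (1S,5R,8R)-8-ethenyl-1,5-dimethyl-6-oxabicyclo[3.2.1]octan-7-one (vinyl anti to the lactone bridge)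
Conditions: TfOH (1.1 equiv), CH2Cl2, −40 → 0 °C; aq. NaHCO3
Reagents that add atoms: none
Why: Brønsted-acid lactonisation of a γ,δ-unsaturated ester: Markovnikov protonation of the trisubstituted alkene gives the tertiary C-10 cation, which the 1,3-syn ester carbonyl captures with loss of the ethyl group as EtOTf; the bridge can only form on the carboxyl face (this fixes C-10), the monosubstituted vinyl group is not protonated, and in the reacting conformer (ester and vinyl trans-diaxial) H-5 is equatorial, so no hydride shift should compete.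

Step 6
Reactants: 9 (R)-(−)-linalool
Product: 10 (R)-tert-butyl[(3,7-dimethylocta-1,6-dien-3-yl)oxy]dimethylsilane
Conditions: TBSOTf, 2,6-lutidine, CH2Cl2, 0 °C
Reagents that add atoms: tert-butyldimethylsilyl trifluoromethanesulfonate (TBSOTf), CC(C)(C)[Si](C)(C)OS(=O)(=O)C(F)(F)F
Why: Silylation of a tertiary alcohol with a silyl triflate; the C-13 stereocentre comes from the chiral pool and is not touched.

Step 7
Reactants: 10 (R)-tert-butyl[(3,7-dimethylocta-1,6-dien-3-yl)oxy]dimethylsilane
Product: 11 (R)-4-[(tert-butyldimethylsilyl)oxy]-4-methylhex-5-enal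
Conditions: O3, CH2Cl2/MeOH, pyridine, Sudan Red 7B, −78 °C; then Me2S
Reagents that add atoms: ozone, [O-][O+]=O
Why: Chemoselective ozonolysis: the electron-rich trisubstituted alkene reacts far faster than the hindered monosubstituted vinyl group next to the silyloxy carbon, and the indicator dye marks the end point.

Step 8
Reactants: 11 (R)-4-[(tert-butyldimethylsilyl)oxy]-4-methylhex-5-enal
Product: 12 (R)-tert-butyl[(7,7-dibromo-3-methylhepta-1,6-dien-3-yl)oxy]dimethylsilane
Conditions: CBr4, PPh3, Zn, CH2Cl2, 0 °C → rt
Reagents that add atoms: carbon tetrabromide, BrC(Br)(Br)Br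
Why: Ramirez dibromo-olefination (first stage of the Corey–Fuchs sequence) of an aldehyde; zinc keeps the medium free of acid, so the silyl ether survives.

Step 9
Reactants: 12 (R)-tert-butyl[(7,7-dibromo-3-methylhepta-1,6-dien-3-yl)oxy]dimethylsilane
Product: 13 (R,Z)-{2-bromo-6-[(tert-butyldimethylsilyl)oxy]-6-methylocta-2,7-dien-1-yl}trimethylsilane
Conditions: Me3SiCH2MgCl, ZnCl2, THF, 0 °C; then 12, PdCl2(DPEphos) (3 mol %), THF, 0 °C → rt
Reagents that add atoms: (trimethylsilyl)methylmagnesium chloride, C[Si](C)(C)C[Mg]Cl (transmetallated in the flask to (trimethylsilyl)methylzinc chloride, C[Si](C)(C)C[Zn]Cl)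
Why: Trans-selective Negishi mono-coupling of a 1,1-dibromoalkene: oxidative addition of zerovalent palladium occurs at the less hindered C–Br bond trans to the chain, so the bromide left behind is cis to the chain (Z) and the silylmethyl group is trans to it.

Step 10
Reactants: 8 (1S,5R,8R)-8-ethenyl-1,5-dimethyl-6-oxabicyclo[3.2.1]octan-7-one; 13 (R,Z)-{2-bromo-6-[(tert-butyldimethylsilyl)oxy]-6-methylocta-2,7-dien-1-yl}trimethylsilane
Product: 15 (1S,5R,8R)-8-{(3E,7R)-7-[(tert-butyldimethylsilyl)oxy]-7-methyl-3-[(trimethylsilyl)methyl]nona-3,8-dien-1-yl}-1,5-dimethyl-6-oxabicyclo[3.2.1]octan-7-one, via B-alkyl-9-BBN borane 14 (not isolated)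
Conditions: 9-BBN, THF, rt; H2O (few drops); then 13, PdCl2(dppf) (5 mol %), AsPh3, Cs2CO3, DMF/THF/H2O, rt
Reagents that add atoms: none
Why: Anti-Markovnikov hydroboration of the only alkene of 8 followed by B-alkyl Suzuki–Miyaura coupling, which proceeds with retention at the alkenyl bromide and so places the ring tether (C-7) cis to C-11; excess borane is quenched before 13, which carries a vinyl group, is added.

Step 11
Reactants: 15 (1S,5R,8R)-8-{(3E,7R)-7-[(tert-butyldimethylsilyl)oxy]-7-methyl-3-[(trimethylsilyl)methyl]nona-3,8-dien-1-yl}-1,5-dimethyl-6-oxabicyclo[3.2.1]octan-7-one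
Product: 16 (1S,4aR,5S,8aS)-5-{(3R)-3-[(tert-butyldimethylsilyl)oxy]-3-methylpent-4-en-1-yl}-1,4a-dimethyl-6-methylidenedecahydronaphthalene-1-carboxylic acid (cis-fused)
Conditions: EtAlCl2 (2.5 equiv), CH2Cl2, −78 → −20 °C; aq. potassium sodium tartrate (KNaC4H4O6), then dil. HCl
Reagents that add atoms: none
Why: Proposed new method: EtAlCl2 binds the lactone carbonyl and the tertiary C10–O bond of the bridged lactone ionises to a C-10 cation/aluminium carboxylate contact ion pair; C-9 of the allylsilane attacks C-10 and the β-silyl cation at C-8 loses Me3Si+ to chloride (SE2'), which delivers the C8=C17 methylene, while work-up frees the C-19 acid. The closest known reactions are the Lewis-acid alkylation of allylsilanes by tertiary alkyl halides and esters (Hosomi–Sakurai type), allylsilane-terminated cation–olefin cyclisations (this is the ring B event of labdane biosynthesis) and the acid ionisation of tertiary γ-lactones in Friedel–Crafts alkylations. Ring B closes in a 6-endo-trig mode (with respect to the C8=C9 bond) through a chair. At C-10 the tether on C-5 is axial and anti to the lactone bridge, so C-9 enters on the face opposite the departing carboxylate (inversion), which should give the cis ring fusion with the C-20 methyl syn to the C-19 acid and H-5; at C-9 the chair transition state places C-11, which is cis to C-7 on the alkene, axial and therefore cis to the C-20 methyl. The step needs ring closure to outrun E1 proton loss, protodesilylation and ionisation of the C-13 silyl ether: the intramolecular six-ring capture, the proton-scavenging alkylaluminium Lewis acid at low temperature and the fact that the lactone carbonyl is the only good Lewis-basic site (the tertiary silyl ether is hindered and a poor donor) are what should secure this.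

Step 12
Reactants: 16 (1S,4aR,5S,8aS)-5-{(3R)-3-[(tert-butyldimethylsilyl)oxy]-3-methylpent-4-en-1-yl}-1,4a-dimethyl-6-methylidenedecahydronaphthalene-1-carboxylic acid
Product: 17 (1S,4aR,5S,8aS)-5-[(3R)-3-hydroxy-3-methylpent-4-en-1-yl]-1,4a-dimethyl-6-methylidenedecahydronaphthalene-1-carboxylic acid
Conditions: TBAF (3 equiv), THF, 45 °C; aq. NH4Cl
Reagents that add atoms: none
Why: Fluoride cleavage of the silyl ether (the allylsilane is gone and the acid is carried as its carboxylate); no stereocentre is touched.

Step 13
Reactants: 17 (1S,4aR,5S,8aS)-5-[(3R)-3-hydroxy-3-methylpent-4-en-1-yl]-1,4a-dimethyl-6-methylidenedecahydronaphthalene-1-carboxylic acid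
Product: 18 (1S,4aR,5S,8aS)-5-[(3R)-3-acetoxy-3-methylpent-4-en-1-yl]-1,4a-dimethyl-6-methylidenedecahydronaphthalene-1-carboxylic acid (target)
Conditions: Ac2O, Et3N, DMAP, CH2Cl2, rt; then aq. NaHCO3/THF
Reagents that add atoms: acetic anhydride, CC(=O)OC(C)=O
Why: DMAP-catalysed acylation of the tertiary allylic alcohol with retention at C-13 under non-ionising basic conditions; the mixed anhydride formed at the hindered C-19 acid is hydrolysed in the bicarbonate work-up.

**Compound list**

1 | ethyl 2-formylpropanoate (racemic) | CCOC(=O)C(C)C=O | starting material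
2 | pent-1-en-3-one (ethyl vinyl ketone) | CCC(=O)C=C | starting material
3 | ethyl (S)-2-formyl-2-methyl-5-oxoheptanoate | CCOC(=O)[C@](C)(C=O)CCC(=O)CC | intermediate (not isolated)
4 | ethyl (S)-1,3-dimethyl-4-oxocyclohex-2-ene-1-carboxylate | CCOC(=O)[C@]1(C)C=C(C)C(=O)CC1 | intermediate
5 | ethyl (1S,4R)-4-hydroxy-1,3-dimethylcyclohex-2-ene-1-carboxylate | CCOC(=O)[C@]1(C)C=C(C)[C@H](O)CC1 | intermediate
6 | (1R,4S)-4-(ethoxycarbonyl)-2,4-dimethylcyclohex-2-en-1-yl pyridine-2-carboxylate | CCOC(=O)[C@]1(C)C=C(C)[C@H](OC(=O)c2ccccn2)CC1 | intermediate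
7 | ethyl (1S,2S)-2-ethenyl-1,3-dimethylcyclohex-3-ene-1-carboxylate | CCOC(=O)[C@]1(C)[C@@H](C=C)C(C)=CCC1 | intermediate
8 | (1S,5R,8R)-8-ethenyl-1,5-dimethyl-6-oxabicyclo[3.2.1]octan-7-one | C=C[C@H]1[C@@]2(C)CCC[C@]1(C)C(=O)O2 | intermediate
9 | (R)-(−)-linalool, (3R)-3,7-dimethylocta-1,6-dien-3-ol | C=C[C@](C)(O)CCC=C(C)C | starting material
10 | (R)-tert-butyl[(3,7-dimethylocta-1,6-dien-3-yl)oxy]dimethylsilane | C=C[C@](C)(O[Si](C)(C)C(C)(C)C)CCC=C(C)C | intermediate
11 | (R)-4-[(tert-butyldimethylsilyl)oxy]-4-methylhex-5-enal | C=C[C@](C)(O[Si](C)(C)C(C)(C)C)CCC=O | intermediate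
12 | (R)-tert-butyl[(7,7-dibromo-3-methylhepta-1,6-dien-3-yl)oxy]dimethylsilane | C=C[C@](C)(O[Si](C)(C)C(C)(C)C)CCC=C(Br)Br | intermediate
13 | (R,Z)-{2-bromo-6-[(tert-butyldimethylsilyl)oxy]-6-methylocta-2,7-dien-1-yl}trimethylsilane | C=C[C@](C)(O[Si](C)(C)C(C)(C)C)CC/C=C(\Br)C[Si](C)(C)C | intermediate
14 | (1S,5R,8R)-8-[2-(9-borabicyclo[3.3.1]nonan-9-yl)ethyl]-1,5-dimethyl-6-oxabicyclo[3.2.1]octan-7-one | C(C[C@H]1[C@@]2(C)CCC[C@]1(C)C(=O)O2)B1C2CCCC1CCC2 | intermediate (not isolated)
15 | (1S,5R,8R)-8-{(3E,7R)-7-[(tert-butyldimethylsilyl)oxy]-7-methyl-3-[(trimethylsilyl)methyl]nona-3,8-dien-1-yl}-1,5-dimethyl-6-oxabicyclo[3.2.1]octan-7-one | C=C[C@](C)(O[Si](C)(C)C(C)(C)C)CC/C=C(/C[Si](C)(C)C)CC[C@H]1[C@@]2(C)CCC[C@]1(C)C(=O)O2 | intermediate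
16 | (1S,4aR,5S,8aS)-5-{(3R)-3-[(tert-butyldimethylsilyl)oxy]-3-methylpent-4-en-1-yl}-1,4a-dimethyl-6-methylidenedecahydronaphthalene-1-carboxylic acid | C=C[C@@](C)(CC[C@H]1C(=C)CC[C@H]2[C@]1(C)CCC[C@]2(C)C(=O)O)O[Si](C)(C)C(C)(C)C | intermediate
17 | (1S,4aR,5S,8aS)-5-[(3R)-3-hydroxy-3-methylpent-4-en-1-yl]-1,4a-dimethyl-6-methylidenedecahydronaphthalene-1-carboxylic acid | C=C[C@@](C)(CC[C@H]1C(=C)CC[C@H]2[C@]1(C)CCC[C@]2(C)C(=O)O)O | intermediate
18 | (1S,4aR,5S,8aS)-5-[(3R)-3-acetoxy-3-methylpent-4-en-1-yl]-1,4a-dimethyl-6-methylidenedecahydronaphthalene-1-carboxylic acid, i.e. (13R)-13-acetoxy-5β-labda-8(17),14-dien-19-oic acid | C=C[C@@](C)(CC[C@H]1C(=C)CC[C@H]2[C@]1(C)CCC[C@]2(C)C(=O)O)OC(C)=O | target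

**Step count**

Total steps: 13. Longest linear sequence: 9 (steps 1–5 and 10–13); the side-chain branch is steps 6–9.

**Steps most likely to fail**

1. Step 11 (Proposed new method). What may go wrong: capture of the C-10 cation on the carboxylate face (trans ring fusion), proton loss from the cation before ring closure, or ionisation of the tertiary allylic silyl ether at C-13.

2. Step 4. What may go wrong: attack of the copper reagent at the less hindered α-carbon (SN2) or at the picolinate carbonyl, instead of at the γ-carbon next to the quaternary centre. The fallback replaces allylic substitution by conjugate addition and sets out from 4. Copper-catalysed 1,4-addition of vinylmagnesium bromide (CuBr·SMe2, THF, −78 °C) to the enone, with trapping of the enolate by PhNTf2, gives the enol triflate ethyl (1S,2S)-2-ethenyl-1,3-dimethyl-4-{[(trifluoromethyl)sulfonyl]oxy}cyclohex-3-ene-1-carboxylate F1. Addition is expected anti to the pseudo-axial ester, but facial control is less secure than in step 4, so the diastereomers would be separated here. Reduction of the triflate (Pd(OAc)2, PPh3, HCO2H, Bu3N, DMF, 60 °C) returns to the route at 7.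

3. Step 5. What may go wrong: a hydride shift from C-5 to the C-10 cation (allyl cation formation and loss of the C-5 stereocentre) or protonation of the vinyl group under the strong acid. The fallback avoids a free cation and sets out from 7. Saponification (KOH, EtOH/H2O, 100 °C) gives (1S,2S)-2-ethenyl-1,3-dimethylcyclohex-3-ene-1-carboxylic acid F2. Iodolactonisation (I2, NaHCO3, MeCN/H2O, 0 °C), in which the carboxylate opens the iodonium ion at the tertiary carbon, gives (1S,4S,5S,8R)-8-ethenyl-4-iodo-1,5-dimethyl-6-oxabicyclo[3.2.1]octan-7-one F3 (iodine trans to the lactone oxygen). Radical deiodination (Bu3SnH, AIBN, benzene, 80 °C) returns to the route at 8.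

Further compounds
F1 | step 4 | ethyl (1S,2S)-2-ethenyl-1,3-dimethyl-4-{[(trifluoromethyl)sulfonyl]oxy}cyclohex-3-ene-1-carboxylate | CCOC(=O)[C@]1(C)[C@@H](C=C)C(C)=C(OS(=O)(=O)C(F)(F)F)CC1
F2 | step 5 | (1S,2S)-2-ethenyl-1,3-dimethylcyclohex-3-ene-1-carboxylic acid | OC(=O)[C@]1(C)[C@@H](C=C)C(C)=CCC1
F3 | step 5 | (1S,4S,5S,8R)-8-ethenyl-4-iodo-1,5-dimethyl-6-oxabicyclo[3.2.1]octan-7-one | C=C[C@H]1[C@@]2(C)[C@@H](I)CC[C@]1(C)C(=O)O2
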